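## Retrosynthetic overview

1. The target 25 comes from the 2,6-dimethoxyphenyl diketone 21 by late arene chemistry: C–H hydroxylation para to the side chain, double ortho-formylation, O-demethylation.
2. 21 comes from the allylic cyclobutanol 18: epoxidation triggers a semipinacol ring expansion (cyclobutanol → cyclopentanone, forming the bond between the quaternary carbon and the cyclopropyl-bearing carbon), then a retro-aldol opens the six-membered carane ring and unveils both ketones.
3. 18 comes from cyclobutanone 10 and the carenyl-lithium 17, made from carone 15 by a Shapiro reaction.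
4. 10 comes from the racemic benzylic acetate 6 and silyl enol ether 8 by a catalytic asymmetric SN1 alkylation (sets the quaternary and the benzylic centres). 15 comes from 6-methylcyclohexenone by asymmetric conjugate addition of isopropenyl, then HBr/KOH cyclopropane closure.
5. Ring order: cyclobutanone (bought) → cyclopropane (built on a cyclohexanone template) → cyclopentanone (ring expansion) → template ring opened; the arene is functionalised last.

In step 4, the catalyst enantiomer that gives the (2R,1′S) isomer 10 is chosen by trial.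

## Route

Step 1
Reactants: 1 resorcinol
Product: 2 1,3-dimethoxybenzene
Conditions: MeI, K2CO3, acetone, reflux
Reagents that add atoms: iodomethane, CI
Why: Williamson ether synthesis; both phenols are capped so that the ring can be lithiated between the two oxygens in the next step.

Step 2
Reactants: 2 1,3-dimethoxybenzene; 3 3-methylbutanal
Product: 6 1-(2,6-dimethoxyphenyl)-3-methylbutyl acetate (racemic), via 2,6-dimethoxyphenyllithium 4 (not isolated), via lithium 1-(2,6-dimethoxyphenyl)-3-methylbutan-1-olate 5 (not isolated)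
Conditions: n-BuLi, THF, 0 °C; 3, −78 °C; then Ac2O, −78 → 20 °C
Reagents that add atoms: acetic anhydride, CC(=O)OC(C)=O
Why: Directed ortho-metalation at the position flanked by both methoxy groups, 1,2-addition to the aldehyde and in situ O-acylation give an easily ionised benzylic acetate; it is racemic because its stereocentre is set in step 4.

Step 3
Reactants: 7 2-methylcyclobutan-1-one
Product: 8 trimethyl[(2-methylcyclobut-1-en-1-yl)oxy]silane
Conditions: Me3SiCl, NaI, Et3N, MeCN, 20 °C
Reagents that add atoms: chlorotrimethylsilane, C[Si](C)(C)Cl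
Why: Silyl enol ether formation under equilibrating conditions (iodotrimethylsilane formed in situ) gives the more substituted, thermodynamic enol ether.

Step 4
Reactants: 6 1-(2,6-dimethoxyphenyl)-3-methylbutyl acetate; 8 trimethyl[(2-methylcyclobut-1-en-1-yl)oxy]silane
Product: 10 (2R)-2-[(1S)-1-(2,6-dimethoxyphenyl)-3-methylbutyl]-2-methylcyclobutan-1-one, via 1-(2,6-dimethoxyphenyl)-3-methylbutyl cation 9 (not isolated)
Conditions: IDPi (3 mol %, of the handedness required for 10; the N-triflyl imidodiphosphorimidate acid built from two like-configured 3,3′-bis[3,5-bis(trifluoromethyl)phenyl]-1,1′-bi-2-naphthol units), 8 (1.5 equiv), toluene, −60 °C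
Reagents that add atoms: none
Why: Proposed new method: an enantioconvergent, diastereoselective SN1 alkylation in which the silylated IDPi ionises racemic 6 to the planar, doubly methoxy-stabilised cation 9 held inside the confined chiral anion, so that one face of the cation meets one face of the tetrasubstituted enol silane in an open antiperiplanar transition state and both the benzylic centre (1′S) and the quaternary centre (2R) are set under catalyst control while silyl transfer to acetate turns the catalyst over; the closest known reaction types are IDPi-catalysed Mukaiyama-type additions of silyl enol ethers through silylium ion pairs and enantioconvergent SN1 substitutions of racemic acetates by silyl nucleophiles under chiral ion-pairing catalysis.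

Step 5
Reactants: 11 6-methylcyclohex-2-en-1-one (racemic); 12 potassium trifluoro(prop-1-en-2-yl)borate
Product: 13 (5R)-2-methyl-5-(prop-1-en-2-yl)cyclohexan-1-one (dihydrocarvone; both C2 epimers)
Conditions: [Rh(cod)2]PF6 (3 mol %), (R)-BINAP, toluene/H2O 10:1, 105 °C
Reagents that add atoms: none
Why: Rhodium-catalysed asymmetric conjugate addition (Hayashi–Miyaura type) of the alkenyltrifluoroborate; the (R)-BINAP complex delivers isopropenyl to one enone face and sets the 5R centre, while the methyl-bearing centre is irrelevant because it becomes sp2 in step 8.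

Step 6
Reactants: 13 (5R)-2-methyl-5-(prop-1-en-2-yl)cyclohexan-1-one
Product: 15 (1S,6R)-3,7,7-trimethylbicyclo[4.1.0]heptan-2-one (carone; both C3 epimers), via (5R)-5-(2-bromopropan-2-yl)-2-methylcyclohexan-1-one 14 (not isolated)
Conditions: HBr, AcOH, 0 °C; evaporate; then KOH, MeOH, 0 → 20 °C
Reagents that add atoms: none
Why: Markovnikov hydrobromination followed by intramolecular enolate alkylation (1,3-elimination, the classical carone synthesis); only the cis-fused bicycle can form, so the 5R centre fixes both cyclopropane stereocentres.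

Step 7
Reactants: 15 (1S,6R)-3,7,7-trimethylbicyclo[4.1.0]heptan-2-one
Product: 16 N′-[(1S,6R)-3,7,7-trimethylbicyclo[4.1.0]heptan-2-ylidene]-2,4,6-tri(propan-2-yl)benzenesulfonohydrazide
Conditions: 2,4,6-triisopropylbenzenesulfonohydrazide, HCl (cat.), THF, 20 °C
Reagents that add atoms: 2,4,6-tri(propan-2-yl)benzenesulfonohydrazide, CC(C)c1cc(C(C)C)c(S(=O)(=O)NN)c(C(C)C)c1
Why: Acid-catalysed hydrazone condensation; the bulky arenesulfonyl group is the one suited to a clean Shapiro reaction.

Step 8
Reactants: 16 N′-[(1S,6R)-3,7,7-trimethylbicyclo[4.1.0]heptan-2-ylidene]-2,4,6-tri(propan-2-yl)benzenesulfonohydrazide; 10 (2R)-2-[(1S)-1-(2,6-dimethoxyphenyl)-3-methylbutyl]-2-methylcyclobutan-1-one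
Product: 18 (2R)-2-[(1R)-1-(2,6-dimethoxyphenyl)-3-methylbutyl]-2-methyl-1-[(1S,6R)-3,7,7-trimethylbicyclo[4.1.0]hept-2-en-2-yl]cyclobutan-1-ol (carbinol centre unassigned), via [(1R,6R)-3,7,7-trimethylbicyclo[4.1.0]hept-2-en-2-yl]lithium 17 (not isolated)
Conditions: 16 (1.3 equiv), n-BuLi (2.6 equiv), TMEDA, THF, −78 → 0 °C; then 10, −78 °C; H2O
Reagents that add atoms: none
Why: Shapiro reaction, in which elimination can only occur towards the methyl-bearing carbon because the cyclopropane bridgehead cannot become sp2, followed by 1,2-addition of vinyllithium 17 to the strained, highly electrophilic cyclobutanone; the new carbinol centre is lost in step 9.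

Step 9
Reactants: 18 (2R)-2-[(1R)-1-(2,6-dimethoxyphenyl)-3-methylbutyl]-2-methyl-1-[(1S,6R)-3,7,7-trimethylbicyclo[4.1.0]hept-2-en-2-yl]cyclobutan-1-ol
Product: 21 (2R,3R)-3-[(1R)-1-(2,6-dimethoxyphenyl)-3-methylbutyl]-2-[(1R,3R)-2,2-dimethyl-3-(3-oxobutyl)cyclopropyl]-3-methylcyclopentan-1-one, via epoxy alcohol 19 (not isolated), via spiro β-hydroxy ketone 20 (not isolated)
Conditions: m-CPBA (1.05 equiv), CH2Cl2, −20 → 0 °C; then MeOH, K2CO3, 20 °C
Reagents that add atoms: 3-chloroperoxybenzoic acid, OOC(=O)c1cccc(Cl)c1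
Why: Prilezhaev epoxidation of the tetrasubstituted allylic alkene is followed by a strain-driven semipinacol ring expansion (epoxy-alcohol type) in which the more electron-rich quaternary cyclobutane carbon migrates with retention to the epoxide carbon next to the carbinol, and the congested spiro aldol 20 then undergoes base-induced retro-aldol cleavage that releases the methyl ketone and an enolisable C2–H, which equilibrates to the 2R isomer with the cyclopropyl group trans to the large benzylic substituent.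

Step 10
Reactants: 21 (2R,3R)-3-[(1R)-1-(2,6-dimethoxyphenyl)-3-methylbutyl]-2-[(1R,3R)-2,2-dimethyl-3-(3-oxobutyl)cyclopropyl]-3-methylcyclopentan-1-one
Product: 23 (2R,3R)-2-[(1R,3R)-2,2-dimethyl-3-(3-oxobutyl)cyclopropyl]-3-[(1R)-1-(4-hydroxy-2,6-dimethoxyphenyl)-3-methylbutyl]-3-methylcyclopentan-1-one, via aryl pinacol boronate 22 (not isolated)
Conditions: bis(pinacolato)diboron, [Ir(OMe)(cod)]2 (1.5 mol %), 4,4′-di-tert-butyl-2,2′-bipyridine, THF, 80 °C; then KHSO5 (Oxone), acetone/H2O, 20 °C
Reagents that add atoms: potassium peroxymonosulfate, [K+].[O-]S(=O)(=O)OO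
Why: Sterically controlled iridium-catalysed C–H borylation takes the only arene C–H flanked by two hydrogens (para to the side chain), and one-pot oxidation of the C–B bond gives the phenol.

Step 11
Reactants: 23 (2R,3R)-2-[(1R,3R)-2,2-dimethyl-3-(3-oxobutyl)cyclopropyl]-3-[(1R)-1-(4-hydroxy-2,6-dimethoxyphenyl)-3-methylbutyl]-3-methylcyclopentan-1-one
Product: 24 5-[(1R)-1-[(1R,2R)-2-[(1R,3R)-2,2-dimethyl-3-(3-oxobutyl)cyclopropyl]-1-methyl-3-oxocyclopentyl]-3-methylbutyl]-2-hydroxy-4,6-dimethoxybenzene-1,3-dicarbaldehyde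
Conditions: Cl2CHOMe (6 equiv), TiCl4 (8 equiv), CH2Cl2, −20 → 0 °C; H2O
Reagents that add atoms: dichloro(methoxy)methane, COC(Cl)Cl; water, O
Why: Rieche formylation; the titanium phenoxide directs electrophilic substitution to the two remaining ring positions, both ortho to the free hydroxyl, and the ring is electron-rich enough to take the second formyl group.

Step 12
Reactants: 24 5-[(1R)-1-[(1R,2R)-2-[(1R,3R)-2,2-dimethyl-3-(3-oxobutyl)cyclopropyl]-1-methyl-3-oxocyclopentyl]-3-methylbutyl]-2-hydroxy-4,6-dimethoxybenzene-1,3-dicarbaldehyde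
Product: 25 5-[(1R)-1-[(1R,2R)-2-[(1R,3R)-2,2-dimethyl-3-(3-oxobutyl)cyclopropyl]-1-methyl-3-oxocyclopentyl]-3-methylbutyl]-2,4,6-trihydroxybenzene-1,3-dicarbaldehyde (target)
Conditions: BCl3, CH2Cl2, −78 → 0 °C; H2O
Reagents that add atoms: none
Why: Chelation-assisted Lewis acid ether cleavage; each methoxy group is ortho to a formyl group, so BCl3 removes both at low temperature without touching the ketones, the cyclopropane or the stereocentres.

## Compound list

1 | resorcinol | Oc1cccc(O)c1 | starting material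
2 | 1,3-dimethoxybenzene | COc1cccc(OC)c1 | intermediate
3 | 3-methylbutanal | CC(C)CC=O | starting material
4 | 2,6-dimethoxyphenyllithium | [Li]c1c(OC)cccc1OC | intermediate
5 | lithium 1-(2,6-dimethoxyphenyl)-3-methylbutan-1-olate (racemic) | [Li]OC(CC(C)C)c1c(OC)cccc1OC | intermediate
6 | 1-(2,6-dimethoxyphenyl)-3-methylbutyl acetate (racemic) | CC(=O)OC(CC(C)C)c1c(OC)cccc1OC | intermediate
7 | 2-methylcyclobutan-1-one (racemic) | CC1CCC1=O | starting material
8 | trimethyl[(2-methylcyclobut-1-en-1-yl)oxy]silane | CC1=C(O[Si](C)(C)C)CC1 | intermediate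
9 | 1-(2,6-dimethoxyphenyl)-3-methylbutyl cation (ion pair with the catalyst anion) | CC(C)C[CH+]c1c(OC)cccc1OC | intermediate
10 | (2R)-2-[(1S)-1-(2,6-dimethoxyphenyl)-3-methylbutyl]-2-methylcyclobutan-1-one | O=C1CC[C@]1(C)[C@@H](CC(C)C)c1c(OC)cccc1OC | intermediate
11 | 6-methylcyclohex-2-en-1-one (racemic) | CC1CCC=CC1=O | starting material
12 | potassium trifluoro(prop-1-en-2-yl)borate | [K+].CC(=C)[B-](F)(F)F | starting material
13 | (5R)-2-methyl-5-(prop-1-en-2-yl)cyclohexan-1-one (both C2 epimers) | CC1CC[C@@H](C(C)=C)CC1=O | intermediate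
14 | (5R)-5-(2-bromopropan-2-yl)-2-methylcyclohexan-1-one (both C2 epimers) | CC1CC[C@@H](C(C)(C)Br)CC1=O | intermediate
15 | (1S,6R)-3,7,7-trimethylbicyclo[4.1.0]heptan-2-one (carone; both C3 epimers) | CC1CC[C@@H]2[C@H](C1=O)C2(C)C | intermediate
16 | N′-[(1S,6R)-3,7,7-trimethylbicyclo[4.1.0]heptan-2-ylidene]-2,4,6-tri(propan-2-yl)benzenesulfonohydrazide | CC1CC[C@@H]2[C@H](C1=NNS(=O)(=O)c3c(C(C)C)cc(C(C)C)cc3C(C)C)C2(C)C | intermediate
17 | [(1R,6R)-3,7,7-trimethylbicyclo[4.1.0]hept-2-en-2-yl]lithium | CC1=C([Li])[C@H]2[C@@H](CC1)C2(C)C | intermediate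
18 | (2R)-2-[(1R)-1-(2,6-dimethoxyphenyl)-3-methylbutyl]-2-methyl-1-[(1S,6R)-3,7,7-trimethylbicyclo[4.1.0]hept-2-en-2-yl]cyclobutan-1-ol (carbinol centre unassigned) | CC1=C(C3(O)CC[C@]3(C)[C@@H](CC(C)C)c4c(OC)cccc4OC)[C@H]2[C@@H](CC1)C2(C)C | intermediate
19 | epoxy alcohol: 18 with the ring C2=C3 double bond of the carene unit epoxidised (epoxide and carbinol centres unassigned, other centres as in 18) | CC12CC[C@@H]3[C@H](C1(O2)C4(O)CC[C@]4(C)[C@@H](CC(C)C)c5c(OC)cccc5OC)C3(C)C | intermediate
20 | spiro β-hydroxy ketone: cyclopentanone spiro-fused through its C2 to C2 of a 3-hydroxy-3,7,7-trimethylbicyclo[4.1.0]heptane, with the quaternary methyl/benzylic carbon as cyclopentanone C3 (spiro and carbinol centres unassigned, other centres as in 18) | CC1(O)CC[C@@H]2[C@H](C13C(=O)CC[C@]3(C)[C@@H](CC(C)C)c4c(OC)cccc4OC)C2(C)C | intermediate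
21 | (2R,3R)-3-[(1R)-1-(2,6-dimethoxyphenyl)-3-methylbutyl]-2-[(1R,3R)-2,2-dimethyl-3-(3-oxobutyl)cyclopropyl]-3-methylcyclopentan-1-one | CC(=O)CC[C@@H]1[C@H]([C@H]2C(=O)CC[C@]2(C)[C@@H](CC(C)C)c2c(OC)cccc2OC)C1(C)C | intermediate
22 | 21 carrying a 4,4,5,5-tetramethyl-1,3,2-dioxaborolan-2-yl group at the arene position para to the side chain | CC(=O)CC[C@@H]1[C@H]([C@H]2C(=O)CC[C@]2(C)[C@@H](CC(C)C)c2c(OC)cc(B3OC(C)(C)C(C)(C)O3)cc2OC)C1(C)C | intermediate
23 | (2R,3R)-2-[(1R,3R)-2,2-dimethyl-3-(3-oxobutyl)cyclopropyl]-3-[(1R)-1-(4-hydroxy-2,6-dimethoxyphenyl)-3-methylbutyl]-3-methylcyclopentan-1-one | CC(=O)CC[C@@H]1[C@H]([C@H]2C(=O)CC[C@]2(C)[C@@H](CC(C)C)c2c(OC)cc(O)cc2OC)C1(C)C | intermediate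
24 | 5-[(1R)-1-[(1R,2R)-2-[(1R,3R)-2,2-dimethyl-3-(3-oxobutyl)cyclopropyl]-1-methyl-3-oxocyclopentyl]-3-methylbutyl]-2-hydroxy-4,6-dimethoxybenzene-1,3-dicarbaldehyde | CC(=O)CC[C@@H]1[C@H]([C@H]2C(=O)CC[C@]2(C)[C@@H](CC(C)C)c2c(OC)c(C=O)c(O)c(C=O)c2OC)C1(C)C | intermediate
25 | 5-[(1R)-1-[(1R,2R)-2-[(1R,3R)-2,2-dimethyl-3-(3-oxobutyl)cyclopropyl]-1-methyl-3-oxocyclopentyl]-3-methylbutyl]-2,4,6-trihydroxybenzene-1,3-dicarbaldehyde | CC(=O)CC[C@@H]1[C@H]([C@H]2C(=O)CC[C@]2(C)[C@@H](CC(C)C)c2c(O)c(C=O)c(O)c(C=O)c2O)C1(C)C | target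

## Step count and risks

Total steps: 12. Longest linear sequence: 8 steps (1 → 2 → 4 → 8 → 9 → 10 → 11 → 12; the branch 5 → 6 → 7 → 8 → … → 12 is equally long).

The three steps most likely to fail:

1. Step 4 (the proposed new asymmetric SN1 alkylation; it may give low ee, low dr, or only elimination of 9 to the styrene). The fallback sets out from 6 and 8 and comes back at 18. 6 and 8 are coupled with achiral Me3SiOTf (5 mol %, CH2Cl2, −78 °C), an established Mukaiyama-type alkylation of silyl enol ethers by benzylic acetates. After chromatographic removal of the other diastereomer this gives the racemic ketone F1 (10 plus its mirror image). The racemate is taken through step 8 with enantiopure 17. This gives 18 together with the diastereomeric allylic alcohol F2 formed from the mirror-image ketone. The two are diastereomers and are separated by chromatography, so the resolution is done by the enantiopure carane partner.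

2. Step 8 (the Shapiro reaction must deprotonate a tertiary C–H, and a hindered vinyllithium must add to a ketone next to a quaternary carbon). The fallback sets out from 15 and comes back at 17. Carone 15 is enolised on its only enolisable side and trapped (KN(SiMe3)2, PhNTf2, THF, −78 °C) as the enol triflate F3. Pd(PPh3)4/LiCl/Me3SnSnMe3 (dioxane, 90 °C) converts it to the vinylstannane F4. Tin–lithium exchange (MeLi, THF, −78 °C) then gives 17 free of sulfinate and excess base, which is used as in step 8.

3. Step 9 (the CH2 rather than the quaternary carbon may migrate, or the developing positive charge next to the gem-dimethylcyclopropane may open the three-membered ring). The fallback sets out from 18 and comes back at 21. Ozonolysis of the tetrasubstituted alkene (O3, CH2Cl2/MeOH, pyridine, −78 °C; Me2S) gives the 1-acylcyclobutanol diketone F5. A base-induced α-ketol rearrangement (KOt-Bu cat., THF, 0 °C) expands the cyclobutanol to the 2-cyclopropyl-2-hydroxycyclopentanone F6 without any cationic centre beside the cyclopropane. SmI2 (THF/MeOH, −78 °C) removes the tertiary α-hydroxyl, and K2CO3/MeOH equilibrates C2 to give 21.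

Further compounds

F1 | step 4 | racemic 2-[1-(2,6-dimethoxyphenyl)-3-methylbutyl]-2-methylcyclobutan-1-one, (2R*,1′S*) diastereomer: 10 plus its enantiomer (SMILES of the (2S,1′R) enantiomer) | O=C1CC[C@@]1(C)[C@H](CC(C)C)c1c(OC)cccc1OC
F2 | step 4 | (2S)-2-[(1S)-1-(2,6-dimethoxyphenyl)-3-methylbutyl]-2-methyl-1-[(1S,6R)-3,7,7-trimethylbicyclo[4.1.0]hept-2-en-2-yl]cyclobutan-1-ol (diastereomer of 18, carbinol centre unassigned) | CC1=C(C3(O)CC[C@@]3(C)[C@H](CC(C)C)c4c(OC)cccc4OC)[C@H]2[C@@H](CC1)C2(C)C
F3 | step 8 | (1S,6R)-3,7,7-trimethylbicyclo[4.1.0]hept-2-en-2-yl trifluoromethanesulfonate | CC1=C(OS(=O)(=O)C(F)(F)F)[C@H]2[C@@H](CC1)C2(C)C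
F4 | step 8 | trimethyl[(1S,6R)-3,7,7-trimethylbicyclo[4.1.0]hept-2-en-2-yl]stannane | CC1=C([Sn](C)(C)C)[C@H]2[C@@H](CC1)C2(C)C
F5 | step 9 | 4-[(1R,3S)-3-({(2R)-2-[(1R)-1-(2,6-dimethoxyphenyl)-3-methylbutyl]-1-hydroxy-2-methylcyclobutyl}carbonyl)-2,2-dimethylcyclopropyl]butan-2-one (carbinol centre unassigned) | CC(=O)CC[C@@H]1[C@H](C(=O)C2(O)CC[C@]2(C)[C@@H](CC(C)C)c2c(OC)cccc2OC)C1(C)C
F6 | step 9 | 2-hydroxy derivative of 21: (3R)-3-[(1R)-1-(2,6-dimethoxyphenyl)-3-methylbutyl]-2-[(1S,3R)-2,2-dimethyl-3-(3-oxobutyl)cyclopropyl]-2-hydroxy-3-methylcyclopentan-1-one (C2 unassigned) | CC(=O)CC[C@@H]1[C@H](C2(O)C(=O)CC[C@]2(C)[C@@H](CC(C)C)c2c(OC)cccc2OC)C1(C)C
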